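**Plan** (locants C1–C15 are those of the target chain: C1 = alkyne CH, ring O bridges C4 and C7, OAc on C6, OH on C9, Br on C3 and C10)

1. Retrosynthesis: the two C–Br bonds (C3, C10) are cut last, back to a 3,10-diol (two SN2 inversions). The C9–C10 bond is cut next: the vicinal C9–OH/C10–Br pair is read as a β-hydroxy boronate (C10–Br ⇐ C10–OH ⇐ C10–B), which divides the target into aldehyde 13 (C1–C9) and gem-diboryl alkane 17 (C10–C15).
2. The 2,5-cis tetrahydrofuran (O, C4, C5, C6, C7) carries O6 and the C8–C9 arm cis on adjacent ring carbons. It is therefore traced to a cis-fused γ-lactone (O6–C9) and then to a C2-symmetric diene-diol.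
3. Forward: Noyori hydrogenation and ylide homologation give the diene-diol. One Pd(II) oxycarbonylation closes the THF (5-exo) and the lactone. Ozonolysis and chelate-controlled alkynylation add C1–C3. Lactone opening gives the C6-acetoxy C9-aldehyde.
4. The chain is then joined at C9–C10 by a Cu-catalysed, ligand-controlled syn addition of 17. This sets C9 and C10 and brings in the E-C12=C13 alkene intact. B→OH (retention), double Appel bromination (inversion at C3 and C10) and desilylation finish the route.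
5. Stereochemistry: C4/C6 from the hydrogenation catalyst; C7 from the cis-lactone constraint; C3 from Cram-chelate addition followed by SN2; C9/C10 from the chiral Cu catalyst, C10 then inverted by bromide.

Key step: step 11

Assumption: 1,5-dichloropentane-2,4-dione (1), bis(pinacolato)borylmethane (14) and (E)-1-bromopent-2-ene (15) are taken as purchasable. Where a catalyst antipode is named, it is the one expected to give the stated configuration.

**Route**

Step 1
Reactants: 1 1,5-dichloropentane-2,4-dione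
Product: 2 (2R,4R)-1,5-dichloropentane-2,4-diol
Conditions: H2 (80 bar), Ru–(S)-BINAP cat., MeOH, 80 °C
Reagents that add atoms: none
Why: Noyori asymmetric hydrogenation of the β-diketone should reduce both carbonyls under catalyst control (the (S)-BINAP complex is expected to give 2R,4R, by analogy with 4-chloro-3-oxobutanoates) and give the anti, C2-symmetric diol that becomes C4 and C6.

Step 2
Reactants: 2 (2R,4R)-1,5-dichloropentane-2,4-diol
Product: 4 (3R,5R)-hepta-1,6-diene-3,5-diol, via bis-epoxide 3 (not isolated)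
Conditions: Me3S+ I− (excess), n-BuLi, THF, −10 °C → rt; aq. work-up
Reagents that add atoms: trimethylsulfonium iodide C[S+](C)C.[I-]
Why: Base should close both chlorohydrins (Williamson), and dimethylsulfonium methylide should open each terminal epoxide and eliminate Me2S to the allylic alcohol (Corey–Chaykovsky-type ylide, epoxide-to-allylic-alcohol homologation); the carbinol centres are not touched.

Step 3
Reactants: 4 (3R,5R)-hepta-1,6-diene-3,5-diol
Product: 5 (3aR,5R,6aR)-5-ethenyltetrahydrofuro[3,2-b]furan-2(3H)-one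
Conditions: PdCl2 (10 mol%), CuCl2 (3 equiv), NaOAc (3 equiv), CO (1 atm), AcOH, rt
Reagents that add atoms: carbon monoxide [C-]#[O+]
Why: Pd(II) alkoxycarbonylation–lactonisation (5-exo oxypalladation, CO insertion, acyl capture by the allylic OH) should desymmetrise the diol; only the alkyl–Pd that is cis to O6 can lactonise, so C7 is set cis to O6 and, because the diol is anti, cis to the C4 vinyl group.

Step 4
Reactants: 5 vinyl lactone
Product: 7 (3aR,5R,6aR)-2-oxohexahydrofuro[3,2-b]furan-5-carbaldehyde, via ozonide 6 (not isolated)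
Conditions: O3, CH2Cl2, −78 °C; then Me2S, −78 °C → rt
Reagents that add atoms: ozone [O-][O+]=O
Why: Ozonolysis with reductive work-up should cleave the only alkene to the C3 aldehyde without touching the three ring stereocentres.

Step 5
Reactants: 7 lactone aldehyde
Product: 8 (3R)-propargylic alcohol lactone
Conditions: TMSC≡CH, EtMgBr, THF, 0 °C; then 7 premixed with MgBr2·OEt2, CH2Cl2, −78 °C; aq. NH4Cl
Reagents that add atoms: ethynyltrimethylsilane C#C[Si](C)(C)C
Why: Cram-chelate-controlled Grignard addition (Mg bridging the ring oxygen and C=O, attack from the side of H-4) should give the syn (3R) carbinol, the lactone being much less electrophilic at −78 °C.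

Step 6
Reactants: 8 (3R)-propargylic alcohol lactone
Product: 9 C3 triethylsilyl ether of the lactone
Conditions: TESCl, imidazole, DMF, 0 °C → rt
Reagents that add atoms: chlorotriethylsilane CC[Si](Cl)(CC)CC
Why: Standard silylation should protect O3 for the hydride, acylation and organocopper steps that follow.

Step 7
Reactants: 9 C3 triethylsilyl ether of the lactone
Product: 10 C6,C9-diol
Conditions: LiBH4, THF, 0 °C → rt; aq. NH4Cl
Reagents that add atoms: none
Why: Borohydride reduction of the γ-lactone to the 1,4-diol should free the secondary C6–OH and the primary C9–OH; silyl ether and silyl alkyne are inert.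

Step 8
Reactants: 10 C6,C9-diol
Product: 12 C6 acetate C9 triethylsilyl ether, via primary TES ether 11 (not isolated)
Conditions: TESCl (1.05 equiv), imidazole, CH2Cl2, −78 °C; then Et3N, DMAP (cat.), Ac2O, −78 → 0 °C
Reagents that add atoms: chlorotriethylsilane CC[Si](Cl)(CC)CC; acetic anhydride CC(=O)OC(C)=O
Why: Chemoselective silylation of the primary alcohol followed by acetylation of the remaining secondary C6–OH in the same flask (sequential protection) should install the target's acetate with O9 distinguished.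

Step 9
Reactants: 12 C6 acetate C9 triethylsilyl ether
Product: 13 C6-acetoxy C9-aldehyde
Conditions: (COCl)2, DMSO, CH2Cl2, −78 → −30 °C; then Et3N, −78 → 0 °C
Reagents that add atoms: none
Why: Under Swern conditions a primary triethylsilyl ether should be oxidised directly to the aldehyde while the secondary TES ether, acetate and silyl alkyne survive.

Step 10
Reactants: 14 bis(pinacolato)borylmethane; 15 (E)-1-bromopent-2-ene
Product: 17 (E)-1,1-bis(pinacolboryl)hex-3-ene, via lithiated diborylmethane 16 (not isolated)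
Conditions: 2,2,6,6-tetramethylpiperidine, n-BuLi, THF, 0 °C; 14; then 15, 0 °C → rt
Reagents that add atoms: none
Why: Deprotonation of the gem-diboronate (carbanion stabilised by two boron atoms) and SN2 alkylation with the primary allylic bromide should give the homoallylic 1,1-diboronate with the E alkene retained.

Step 11
Reactants: 13 C6-acetoxy C9-aldehyde; 17 (E)-1,1-bis(pinacolboryl)hex-3-ene
Product: 18 (9S,10S)-syn-β-hydroxy boronate
Conditions: Cu(MeCN)4PF6 (10 mol%), BINOL-derived monodentate phosphoramidite L* (20 mol%), LiOtBu (1.3 equiv, premixed with 17), THF, 0 °C → rt; aq. NH4Cl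
Reagents that add atoms: none
Why: Proposed new method: tert-butoxide converts 17 into its borate, one boryl group is transmetalated to the phosphoramidite–Cu(I) centre, and the resulting α-boryl alkylcopper, whose C10 epimers interconvert, should add to the aldehyde of 13 through a closed four-centre carbonyl insertion, after which the copper alkoxide is released and Cu–OtBu is regenerated. The closest known reaction type is the Cu–phosphoramidite-catalysed enantio- and syn-selective 1,2-addition of 1,1-diborylalkanes to aryl and alkenyl aldehydes; an enolisable β-alkoxy aldehyde is the untested substrate class. No ring is closed. C9 (S) and C10 (S) should both be set by the chiral ligand, which selects the aldehyde face and, dynamically, the copper-bearing configuration at C10 so that O and B end syn; the ligand antipode is chosen so that this control overrides the weak 1,3-bias of the C7 ether oxygen. The step needs chemoselectivity for the aldehyde over the C6 acetate and suppression of enolisation (aldol, retro-oxa-Michael opening of the THF), which is secured by binding the base as the borate before 13 is added, by the far higher electrophilicity of the aldehyde, and by masking the alkyne C–H and O3 as silyl groups so that no acidic site competes for copper. The boryl group left on C10 is the latent bromide (oxidation with retention, then displacement with inversion), and the E-C12=C13 alkene arrives intact.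

Step 12
Reactants: 18 (9S,10S)-syn-β-hydroxy boronate
Product: 19 C9 triisopropylsilyl ether of the boronate
Conditions: TIPSOTf, 2,6-lutidine, CH2Cl2, −40 → 0 °C
Reagents that add atoms: triisopropylsilyl trifluoromethanesulfonate CC(C)[Si](OS(=O)(=O)C(F)(F)F)(C(C)C)C(C)C
Why: Silyl triflate silylation of the hindered secondary alcohol should mark O9 as the oxygen that is kept and prevent boron–Wittig-type elimination in the next step.

Step 13
Reactants: 19 C9 triisopropylsilyl ether of the boronate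
Product: 20 (9S,10S)-C10 alcohol
Conditions: NaBO3·4H2O, THF/H2O (1:1), rt
Reagents that add atoms: sodium perborate [Na+].[Na+].O[B-]1(O)OO[B-](O)(O)OO1
Why: Perborate oxidation of the C–B bond (1,2-migration from boron to oxygen) should proceed with retention at C10 and is mild enough for the acetate, giving the syn diol with only O10 free.

Step 14
Reactants: 20 (9S,10S)-C10 alcohol
Product: 21 (3R,10S)-3,10-diol with terminal alkyne
Conditions: TBAF, AcOH (1:1), THF, 0 °C → rt
Reagents that add atoms: none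
Why: Buffered fluoride should remove the alkynyl TMS group and the less hindered secondary TES ether, while the bulky TIPS ether and the acetate persist (selective desilylation).

Step 15
Reactants: 21 (3R,10S)-3,10-diol with terminal alkyne
Product: 22 (3S,10R)-dibromide C9 triisopropylsilyl ether
Conditions: CBr4, PPh3, 2,6-di-tert-butyl-4-methylpyridine, CH2Cl2, 0 °C → rt
Reagents that add atoms: carbon tetrabromide BrC(Br)(Br)Br
Why: In the Appel reaction both alkoxyphosphonium ions should be displaced by bromide in SN2 fashion, inverting C3 (R→S) and C10 (S→R), while the TIPS ether shields O9.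

Step 16
Reactants: 22 (3S,10R)-dibromide C9 triisopropylsilyl ether
Product: 23 target, (2R,3R,5R)-5-[(1S)-1-bromoprop-2-yn-1-yl]-2-[(2S,3R,5E)-3-bromo-2-hydroxyoct-5-en-1-yl]tetrahydrofuran-3-yl acetate
Conditions: aq. HF (48%), MeCN, 0 °C → rt
Reagents that add atoms: none
Why: Acidic fluoride should cleave the TIPS ether (desilylation) without a basic or nucleophilic species that could attack the propargylic bromide, the secondary bromide or the acetate.

**Compound list**

1 | 1,5-dichloropentane-2,4-dione | O=C(CCl)CC(=O)CCl | starting material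
2 | (2R,4R)-1,5-dichloropentane-2,4-diol | ClC[C@H](O)C[C@@H](O)CCl | intermediate
3 | (2R,4R)-1,2:4,5-diepoxypentane | C1O[C@@H]1C[C@@H]1CO1 | intermediate (not isolated)
4 | (3R,5R)-hepta-1,6-diene-3,5-diol | C=C[C@H](O)C[C@@H](O)C=C | intermediate
5 | (3aR,5R,6aR)-5-ethenyltetrahydrofuro[3,2-b]furan-2(3H)-one | C=C[C@H]1C[C@H]2OC(=O)C[C@H]2O1 | intermediate
6 | (3aR,5R,6aR)-5-(1,2,4-trioxolan-3-yl)tetrahydrofuro[3,2-b]furan-2(3H)-one (ozonide, mixture at the trioxolane carbon) | C1OOC(O1)[C@H]2C[C@H]3OC(=O)C[C@H]3O2 | intermediate (not isolated)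
7 | (3aR,5R,6aR)-2-oxohexahydrofuro[3,2-b]furan-5-carbaldehyde | O=C[C@H]1C[C@H]2OC(=O)C[C@H]2O1 | intermediate
8 | (3aR,5R,6aR)-5-[(1R)-1-hydroxy-3-(trimethylsilyl)prop-2-yn-1-yl]tetrahydrofuro[3,2-b]furan-2(3H)-one | C[Si](C)(C)C#C[C@@H](O)[C@H]1C[C@H]2OC(=O)C[C@H]2O1 | intermediate
9 | (3aR,5R,6aR)-5-[(1R)-1-(triethylsilyloxy)-3-(trimethylsilyl)prop-2-yn-1-yl]tetrahydrofuro[3,2-b]furan-2(3H)-one | C[Si](C)(C)C#C[C@@H](O[Si](CC)(CC)CC)[C@H]1C[C@H]2OC(=O)C[C@H]2O1 | intermediate
10 | (2R,3R,5R)-2-(2-hydroxyethyl)-5-[(1R)-1-(triethylsilyloxy)-3-(trimethylsilyl)prop-2-yn-1-yl]tetrahydrofuran-3-ol | C[Si](C)(C)C#C[C@@H](O[Si](CC)(CC)CC)[C@H]1C[C@@H](O)[C@@H](CCO)O1 | intermediate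
11 | (2R,3R,5R)-2-[2-(triethylsilyloxy)ethyl]-5-[(1R)-1-(triethylsilyloxy)-3-(trimethylsilyl)prop-2-yn-1-yl]tetrahydrofuran-3-ol | C[Si](C)(C)C#C[C@@H](O[Si](CC)(CC)CC)[C@H]1C[C@@H](O)[C@@H](CCO[Si](CC)(CC)CC)O1 | intermediate (not isolated)
12 | (2R,3R,5R)-2-[2-(triethylsilyloxy)ethyl]-5-[(1R)-1-(triethylsilyloxy)-3-(trimethylsilyl)prop-2-yn-1-yl]tetrahydrofuran-3-yl acetate | C[Si](C)(C)C#C[C@@H](O[Si](CC)(CC)CC)[C@H]1C[C@@H](OC(C)=O)[C@@H](CCO[Si](CC)(CC)CC)O1 | intermediate
13 | (2R,3R,5R)-2-(2-oxoethyl)-5-[(1R)-1-(triethylsilyloxy)-3-(trimethylsilyl)prop-2-yn-1-yl]tetrahydrofuran-3-yl acetate | C[Si](C)(C)C#C[C@@H](O[Si](CC)(CC)CC)[C@H]1C[C@@H](OC(C)=O)[C@@H](CC=O)O1 | intermediate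
14 | 2,2'-methylenebis(4,4,5,5-tetramethyl-1,3,2-dioxaborolane) | CC1(C)OB(CB2OC(C)(C)C(C)(C)O2)OC1(C)C | starting material
15 | (E)-1-bromopent-2-ene | CC/C=C/CBr | starting material
16 | lithio-bis(4,4,5,5-tetramethyl-1,3,2-dioxaborolan-2-yl)methane | [Li]C(B1OC(C)(C)C(C)(C)O1)B1OC(C)(C)C(C)(C)O1 | intermediate (not isolated)
17 | (E)-2,2'-(hex-3-ene-1,1-diyl)bis(4,4,5,5-tetramethyl-1,3,2-dioxaborolane) | CC/C=C/CC(B1OC(C)(C)C(C)(C)O1)B1OC(C)(C)C(C)(C)O1 | intermediate
18 | (2R,3R,5R)-2-[(2S,3S,5E)-2-hydroxy-3-(4,4,5,5-tetramethyl-1,3,2-dioxaborolan-2-yl)oct-5-en-1-yl]-5-[(1R)-1-(triethylsilyloxy)-3-(trimethylsilyl)prop-2-yn-1-yl]tetrahydrofuran-3-yl acetate | C[Si](C)(C)C#C[C@@H](O[Si](CC)(CC)CC)[C@H]1C[C@@H](OC(C)=O)[C@@H](C[C@H](O)[C@@H](B2OC(C)(C)C(C)(C)O2)C/C=C/CC)O1 | intermediate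
19 | (2R,3R,5R)-2-[(2S,3S,5E)-3-(4,4,5,5-tetramethyl-1,3,2-dioxaborolan-2-yl)-2-(triisopropylsilyloxy)oct-5-en-1-yl]-5-[(1R)-1-(triethylsilyloxy)-3-(trimethylsilyl)prop-2-yn-1-yl]tetrahydrofuran-3-yl acetate | C[Si](C)(C)C#C[C@@H](O[Si](CC)(CC)CC)[C@H]1C[C@@H](OC(C)=O)[C@@H](C[C@H](O[Si](C(C)C)(C(C)C)C(C)C)[C@@H](B2OC(C)(C)C(C)(C)O2)C/C=C/CC)O1 | intermediate
20 | (2R,3R,5R)-2-[(2S,3S,5E)-3-hydroxy-2-(triisopropylsilyloxy)oct-5-en-1-yl]-5-[(1R)-1-(triethylsilyloxy)-3-(trimethylsilyl)prop-2-yn-1-yl]tetrahydrofuran-3-yl acetate | C[Si](C)(C)C#C[C@@H](O[Si](CC)(CC)CC)[C@H]1C[C@@H](OC(C)=O)[C@@H](C[C@H](O[Si](C(C)C)(C(C)C)C(C)C)[C@@H](O)C/C=C/CC)O1 | intermediate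
21 | (2R,3R,5R)-2-[(2S,3S,5E)-3-hydroxy-2-(triisopropylsilyloxy)oct-5-en-1-yl]-5-[(1R)-1-hydroxyprop-2-yn-1-yl]tetrahydrofuran-3-yl acetate | C#C[C@@H](O)[C@H]1C[C@@H](OC(C)=O)[C@@H](C[C@H](O[Si](C(C)C)(C(C)C)C(C)C)[C@@H](O)C/C=C/CC)O1 | intermediate
22 | (2R,3R,5R)-5-[(1S)-1-bromoprop-2-yn-1-yl]-2-[(2S,3R,5E)-3-bromo-2-(triisopropylsilyloxy)oct-5-en-1-yl]tetrahydrofuran-3-yl acetate | C#C[C@H](Br)[C@H]1C[C@@H](OC(C)=O)[C@@H](C[C@H](O[Si](C(C)C)(C(C)C)C(C)C)[C@H](Br)C/C=C/CC)O1 | intermediate
23 | (2R,3R,5R)-5-[(1S)-1-bromoprop-2-yn-1-yl]-2-[(2S,3R,5E)-3-bromo-2-hydroxyoct-5-en-1-yl]tetrahydrofuran-3-yl acetate | C#C[C@H](Br)[C@H]1C[C@@H](OC(C)=O)[C@@H](C[C@H](O)[C@H](Br)C/C=C/CC)O1 | target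

**Summary**

Total step count: 16. Longest linear sequence: 15 steps (steps 1–9 and 11–16); step 10 makes the second fragment.

**Steps most likely to fail, with fallbacks**

Step 11 (Proposed new method). The base may enolise the aldehyde faster than copper adds, leading to self-aldol or retro-oxa-Michael opening of the tetrahydrofuran. Catalyst control may also fail against the substrate bias, so that facial selectivity at C9 is poor. The fallback uses known chemistry and sets out from 13. Brown alkoxyallylboration with (Z)-γ-(methoxymethoxy)allyl-diisopinocampheylborane (antipode chosen for 9S,10S) should give the syn C9-hydroxy C10-MOM ether with a C11=C12 vinyl group F1. TIPSOTf/2,6-lutidine should give the C9 TIPS ether F2. 9-BBN followed by NaBO3 should give the C12 primary alcohol F3, and Dess–Martin oxidation the C12 aldehyde F4. Julia–Kocienski olefination with premetalated 1-phenyl-5-(propylsulfonyl)-1H-tetrazole (KHMDS, −78 °C) should give the (E)-C12=C13 alkene F5. Me2BBr at −78 °C should then remove the MOM group, and the route is rejoined at 20.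

Step 15. The propargylic alkoxyphosphonium ion may be opened in SN2′ fashion to a bromoallene. The propargylic bromide may epimerise by bromide exchange while the slower substitution at C10 is still running. E2 elimination may compete at C10. The fallback sets out from 20 and separates the two brominations. CBr4/P(n-Oct)3 in toluene at 70 °C, with O3 still silylated, should brominate C10 alone with inversion to give the C10 bromide F6. TBAF/AcOH should then give the propargylic alcohol F7, and MsCl/Et3N at −20 °C the propargylic mesylate F8. Displacement with LiBr in THF at 0 °C (SN2, inversion) rejoins the route at 22.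

Step 5. Chelation may be incomplete, so that Felkin–Anh addition competes and facial selectivity at C3 is poor. The α-alkoxy aldehyde may also epimerise at C4. The fallback sets out from 7 and replaces substrate control by reagent control. Addition of lithium (trimethylsilyl)acetylide without stereocontrol should give the C3-epimeric carbinols F9. Dess–Martin oxidation should give the ynone F10. Noyori asymmetric transfer hydrogenation (Ru–TsDPEN, antipode chosen for 3R, i-PrOH) rejoins the route at 8.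

Further compounds
F1 | step 11 | (2R,3R,5R)-2-[(2S,3S)-2-hydroxy-3-(methoxymethoxy)pent-4-en-1-yl]-5-[(1R)-1-(triethylsilyloxy)-3-(trimethylsilyl)prop-2-yn-1-yl]tetrahydrofuran-3-yl acetate | C[Si](C)(C)C#C[C@@H](O[Si](CC)(CC)CC)[C@H]1C[C@@H](OC(C)=O)[C@@H](C[C@H](O)[C@@H](OCOC)C=C)O1
F2 | step 11 | (2R,3R,5R)-2-[(2S,3S)-3-(methoxymethoxy)-2-(triisopropylsilyloxy)pent-4-en-1-yl]-5-[(1R)-1-(triethylsilyloxy)-3-(trimethylsilyl)prop-2-yn-1-yl]tetrahydrofuran-3-yl acetate | C[Si](C)(C)C#C[C@@H](O[Si](CC)(CC)CC)[C@H]1C[C@@H](OC(C)=O)[C@@H](C[C@H](O[Si](C(C)C)(C(C)C)C(C)C)[C@@H](OCOC)C=C)O1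
F3 | step 11 | (2R,3R,5R)-2-[(2S,3S)-5-hydroxy-3-(methoxymethoxy)-2-(triisopropylsilyloxy)pentyl]-5-[(1R)-1-(triethylsilyloxy)-3-(trimethylsilyl)prop-2-yn-1-yl]tetrahydrofuran-3-yl acetate | C[Si](C)(C)C#C[C@@H](O[Si](CC)(CC)CC)[C@H]1C[C@@H](OC(C)=O)[C@@H](C[C@H](O[Si](C(C)C)(C(C)C)C(C)C)[C@@H](OCOC)CCO)O1
F4 | step 11 | (2R,3R,5R)-2-[(2S,3S)-3-(methoxymethoxy)-5-oxo-2-(triisopropylsilyloxy)pentyl]-5-[(1R)-1-(triethylsilyloxy)-3-(trimethylsilyl)prop-2-yn-1-yl]tetrahydrofuran-3-yl acetate | C[Si](C)(C)C#C[C@@H](O[Si](CC)(CC)CC)[C@H]1C[C@@H](OC(C)=O)[C@@H](C[C@H](O[Si](C(C)C)(C(C)C)C(C)C)[C@@H](OCOC)CC=O)O1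
F5 | step 11 | (2R,3R,5R)-2-[(2S,3S,5E)-3-(methoxymethoxy)-2-(triisopropylsilyloxy)oct-5-en-1-yl]-5-[(1R)-1-(triethylsilyloxy)-3-(trimethylsilyl)prop-2-yn-1-yl]tetrahydrofuran-3-yl acetate | C[Si](C)(C)C#C[C@@H](O[Si](CC)(CC)CC)[C@H]1C[C@@H](OC(C)=O)[C@@H](C[C@H](O[Si](C(C)C)(C(C)C)C(C)C)[C@@H](OCOC)C/C=C/CC)O1
F6 | step 15 | (2R,3R,5R)-2-[(2S,3R,5E)-3-bromo-2-(triisopropylsilyloxy)oct-5-en-1-yl]-5-[(1R)-1-(triethylsilyloxy)-3-(trimethylsilyl)prop-2-yn-1-yl]tetrahydrofuran-3-yl acetate | C[Si](C)(C)C#C[C@@H](O[Si](CC)(CC)CC)[C@H]1C[C@@H](OC(C)=O)[C@@H](C[C@H](O[Si](C(C)C)(C(C)C)C(C)C)[C@H](Br)C/C=C/CC)O1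
F7 | step 15 | (2R,3R,5R)-2-[(2S,3R,5E)-3-bromo-2-(triisopropylsilyloxy)oct-5-en-1-yl]-5-[(1R)-1-hydroxyprop-2-yn-1-yl]tetrahydrofuran-3-yl acetate | C#C[C@@H](O)[C@H]1C[C@@H](OC(C)=O)[C@@H](C[C@H](O[Si](C(C)C)(C(C)C)C(C)C)[C@H](Br)C/C=C/CC)O1
F8 | step 15 | (2R,3R,5R)-2-[(2S,3R,5E)-3-bromo-2-(triisopropylsilyloxy)oct-5-en-1-yl]-5-[(1R)-1-(methanesulfonyloxy)prop-2-yn-1-yl]tetrahydrofuran-3-yl acetate | C#C[C@@H](OS(C)(=O)=O)[C@H]1C[C@@H](OC(C)=O)[C@@H](C[C@H](O[Si](C(C)C)(C(C)C)C(C)C)[C@H](Br)C/C=C/CC)O1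
F9 | step 5 | (3aR,5R,6aR)-5-[1-hydroxy-3-(trimethylsilyl)prop-2-yn-1-yl]tetrahydrofuro[3,2-b]furan-2(3H)-one (both C3 epimers) | C[Si](C)(C)C#CC(O)[C@H]1C[C@H]2OC(=O)C[C@H]2O1
F10 | step 5 | (3aR,5R,6aR)-5-[3-(trimethylsilyl)prop-2-ynoyl]tetrahydrofuro[3,2-b]furan-2(3H)-one | C[Si](C)(C)C#CC(=O)[C@H]1C[C@H]2OC(=O)C[C@H]2O1
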